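**Assumption:** (S)-1-bromo-3-chloro-2-methylpropane, geometrically pure (E)-2-bromobut-2-ene and PMB-protected glycolaldehyde are taken as commercially available.

## Retrosynthetic overview

1. Target ⇒ HF desilylation and Yamaguchi esterification of a cis-5-hydroxy-δ-lactone with a bis-TBS dienoic acid.
2. Key disconnection: the C4–C5 bond of the oxan-2-one ring, made by photoredox decarboxylative radical (Giese) addition of an acyclic α-alkoxy radical to methyl acrylate. This step sets ring C5 under control of the neighbouring carbinol, and the δ-lactone, the only ring built, closes in the same operation.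
3. The radical precursor (β-hydroxy-α-PMB-oxy acid) ⇒ proline cross-aldol of the side-chain aldehyde with PMB-glycolaldehyde, then Pinnick oxidation; the glycolaldehyde carbonyl carbon is a traceless handle.
4. Side-chain aldehyde ⇒ nickel-catalysed radical sp3–sp2 cross-electrophile coupling, then invertive coupling of the derived Grignard reagent with ethyl (S)-lactate triflate and ester reduction.
5. Dienoic acid ⇒ rhodium-catalysed asymmetric alkenyl addition to furan-2(5H)-one (purchased ring, later opened by LiAlH4), silylation, SeO2 allylic oxidation, Doebner condensation.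

## Route

**Step 1**
Reactants: 1 (S)-1-bromo-3-chloro-2-methylpropane; 2 (E)-2-bromobut-2-ene
Product: 3 (2R,4E)-1-chloro-2,4-dimethylhex-4-ene
Conditions: NiBr2·glyme (5 mol%), 4,4′-di-tert-butyl-2,2′-bipyridine (5 mol%), Zn dust (2 equiv), DMA, 25 °C
Reagents that add atoms: none
Why: Nickel-catalysed reductive cross-electrophile coupling (Weix type): the alkenyl bromide adds to zerovalent nickel with retention of the E geometry, the primary alkyl radical formed from the C–Br bond is captured by nickel and reductive elimination forms the sp3–sp2 bond, while the C–Cl bond and the non-reacting stereocentre are carried through.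

**Step 2**
Reactants: 4 ethyl (S)-lactate
Product: 5 ethyl (2S)-2-[(trifluoromethanesulfonyl)oxy]propanoate
Conditions: Tf2O (1.1 equiv), 2,6-lutidine (1.2 equiv), CH2Cl2, −78 → 0 °C
Reagents that add atoms: trifluoromethanesulfonic anhydride, O=S(=O)(OS(=O)(=O)C(F)(F)F)C(F)(F)F
Why: Sulfonylation at oxygen only, so the lactate stereocentre is retained and becomes a leaving group for the next step.

**Step 3**
Reactants: 3 (2R,4E)-1-chloro-2,4-dimethylhex-4-ene; 5 ethyl (2S)-2-[(trifluoromethanesulfonyl)oxy]propanoate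
Product: 7 ethyl (2S,4S,6E)-2,4,6-trimethyloct-6-enoate, via Grignard reagent 6 (not isolated)
Conditions: Mg turnings (1.3 equiv), I2 (cat.), THF, 65 °C; then 5, ZnCl2 (10 mol%), THF, 0 °C
Reagents that add atoms: none
Why: Zinc-catalysed stereospecific sp3–sp3 coupling of a Grignard reagent with an α-triflyloxy ester (SN2 via a triorganozincate, complete inversion), which converts the (S)-lactate carbon into the (2S)-methyl centre and so sets the 2,4-anti dimethyl array.

**Step 4**
Reactants: 7 ethyl (2S,4S,6E)-2,4,6-trimethyloct-6-enoate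
Product: 8 (2S,4S,6E)-2,4,6-trimethyloct-6-enal
Conditions: i-Bu2AlH (1.05 equiv), CH2Cl2, −78 °C; aqueous potassium sodium tartrate
Reagents that add atoms: none
Why: Half-reduction of the ester through the aluminium hemiacetal that is stable at −78 °C; the α-stereocentre is not enolised and the aldehyde is used at once.

**Step 5**
Reactants: 8 (2S,4S,6E)-2,4,6-trimethyloct-6-enal; 9 2-[(4-methoxyphenyl)methoxy]acetaldehyde
Product: 10 (2R,3R,4S,6S,8E)-3-hydroxy-2-[(4-methoxyphenyl)methoxy]-4,6,8-trimethyldec-8-enal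
Conditions: D-proline (20 mol%), DMF, 4 °C, 9 (2 equiv) added by syringe pump over 24 h
Reagents that add atoms: none
Why: Proline-catalysed direct cross-aldol reaction with the α-oxyaldehyde 9 as enamine donor (MacMillan-type α-oxyaldehyde aldol, Houk–List transition state): D-proline directs attack to the aldehyde face that gives the (3R) carbinol, which is also the Felkin face of 8 (matched case), and the C2 centre formed at the same time need not be controlled because step 7 erases it.

**Step 6**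
Reactants: 10 (2R,3R,4S,6S,8E)-3-hydroxy-2-[(4-methoxyphenyl)methoxy]-4,6,8-trimethyldec-8-enal
Product: 11 (2R,3R,4S,6S,8E)-3-hydroxy-2-[(4-methoxyphenyl)methoxy]-4,6,8-trimethyldec-8-enoic acid
Conditions: NaClO2 (3 equiv), NaH2PO4 (3 equiv), 2-methylbut-2-ene (20 equiv), t-BuOH/H2O, 0 °C
Reagents that add atoms: sodium chlorite, [Na+].[O-]Cl=O
Why: Pinnick oxidation: chlorous acid oxidises only the aldehyde, the hypochlorous acid by-product is trapped by 2-methylbut-2-ene so the trisubstituted alkene and the PMB ether survive, and no stereocentre is touched.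

**Step 7 (key step)**
Reactants: 11 (2R,3R,4S,6S,8E)-3-hydroxy-2-[(4-methoxyphenyl)methoxy]-4,6,8-trimethyldec-8-enoic acid; 12 methyl acrylate
Product: 14 (5R,6R)-6-[(2S,4S,6E)-4,6-dimethyloct-6-en-2-yl]-5-[(4-methoxyphenyl)methoxy]oxan-2-one, via hydroxy ester 13 (not isolated)
Conditions: Ir[dF(CF3)ppy]2(dtbbpy)PF6 (1 mol%), K2HPO4 (1.2 equiv), 12 (3 equiv), DMF, blue LEDs, 23 °C; then pyridinium p-toluenesulfonate (10 mol%), toluene, 60 °C
Reagents that add atoms: none
Why: Proposed new method: visible-light decarboxylation of the α-alkoxy carboxylate gives a planar α-alkoxy radical at C2 of 11 (the aldol stereocentre is erased), which should add to methyl acrylate anti to the vicinal C–O bond with the bulky chain turned toward the radical hydrogen (Felkin–Anh-type polar model, reinforced by an internal O–H···O(PMB) five-membered hydrogen bond that mimics the trans-selective 2,2-dimethyl-1,3-dioxolan-4-yl radicals), so the new C–C bond forms threo to the free hydroxyl, and because the other oxygen is blocked as its PMB ether the hydroxy ester can only close to the cis-(5R,6R) δ-lactone; the closest known reaction types are the iridium-photocatalysed decarboxylative Giese addition of α-oxy acids and trans-selective additions of dioxolanyl radicals to acrylates.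

**Step 8**
Reactants: 14 (5R,6R)-6-[(2S,4S,6E)-4,6-dimethyloct-6-en-2-yl]-5-[(4-methoxyphenyl)methoxy]oxan-2-one
Product: 15 (5R,6R)-6-[(2S,4S,6E)-4,6-dimethyloct-6-en-2-yl]-5-hydroxyoxan-2-one
Conditions: DDQ (1.3 equiv), CH2Cl2/pH 7 phosphate buffer (10:1), 0 °C
Reagents that add atoms: none
Why: Oxidative PMB cleavage (hydride abstraction from the electron-rich benzylic ether, then hydrolysis of the oxocarbenium ion) under neutral buffered conditions, chosen so that neither acid nor base can trigger translactonisation; stereocentres untouched.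

**Step 9**
Reactants: 16 furan-2(5H)-one; 17 (2-methylprop-1-en-1-yl)boronic acid
Product: 18 (4R)-4-(2-methylprop-1-en-1-yl)oxolan-2-one
Conditions: [Rh(OH)(cod)]2 (2.5 mol%), (R)-BINAP (6 mol%), 17 (2.5 equiv), dioxane/H2O (10:1), 50 °C
Reagents that add atoms: none
Why: Hayashi–Miyaura rhodium-catalysed asymmetric 1,4-addition: the (R)-BINAP–rhodium alkenyl species adds to the butenolide on the same face as in the cyclopentenone series, which here corresponds to the (4R) lactone, and water protonates the rhodium enolate.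

**Step 10**
Reactants: 18 (4R)-4-(2-methylprop-1-en-1-yl)oxolan-2-one
Product: 19 (2R)-2-(2-methylprop-1-en-1-yl)butane-1,4-diol
Conditions: LiAlH4 (1.5 equiv), THF, 0 → 23 °C; aqueous NaOH work-up
Reagents that add atoms: none
Why: Hydride reduction of the lactone to the 1,4-diol without touching the trisubstituted alkene or the stereocentre.

**Step 11**
Reactants: 19 (2R)-2-(2-methylprop-1-en-1-yl)butane-1,4-diol
Product: 20 (2R)-1,4-bis[(tert-butyldimethylsilyl)oxy]-2-(2-methylprop-1-en-1-yl)butane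
Conditions: TBSCl (2.4 equiv), imidazole (5 equiv), DMF, 23 °C
Reagents that add atoms: tert-butyldimethylsilyl chloride, CC(C)(C)[Si](C)(C)Cl
Why: Imidazole-promoted silylation of both primary alcohols, so that later only the carboxylic acid can be esterified.

**Step 12**
Reactants: 20 (2R)-1,4-bis[(tert-butyldimethylsilyl)oxy]-2-(2-methylprop-1-en-1-yl)butane
Product: 22 (2E,4R)-6-[(tert-butyldimethylsilyl)oxy]-4-{[(tert-butyldimethylsilyl)oxy]methyl}-2-methylhex-2-enal, via allylic alcohol 21 (not isolated)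
Conditions: SeO2 (0.3 equiv), t-BuOOH (3 equiv), CH2Cl2, 23 °C; then MnO2 (15 equiv), CH2Cl2, 23 °C
Reagents that add atoms: selenium dioxide (catalytic oxygen carrier), O=[Se]=O; tert-butyl hydroperoxide (terminal oxygen source), CC(C)(C)OO
Why: Sharpless SeO2/t-BuOOH allylic oxidation (ene reaction, then [2,3]-sigmatropic shift) attacks only the (E)-methyl group at the more substituted alkene terminus, and MnO2 then takes the allylic alcohol to the (E)-enal, leaving the silyl ethers and the allylic stereocentre intact.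

**Step 13**
Reactants: 22 (2E,4R)-6-[(tert-butyldimethylsilyl)oxy]-4-{[(tert-butyldimethylsilyl)oxy]methyl}-2-methylhex-2-enal; 23 malonic acid
Product: 24 (2E,4E,6R)-8-[(tert-butyldimethylsilyl)oxy]-6-{[(tert-butyldimethylsilyl)oxy]methyl}-4-methylocta-2,4-dienoic acid
Conditions: pyridine, piperidine (10 mol%), 70 °C
Reagents that add atoms: none
Why: Knoevenagel–Doebner condensation with in situ decarboxylation gives the (2E)-dienoic acid directly; the 4E alkene and the stereocentre are not affected.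

**Step 14**
Reactants: 15 (5R,6R)-6-[(2S,4S,6E)-4,6-dimethyloct-6-en-2-yl]-5-hydroxyoxan-2-one; 24 (2E,4E,6R)-8-[(tert-butyldimethylsilyl)oxy]-6-{[(tert-butyldimethylsilyl)oxy]methyl}-4-methylocta-2,4-dienoic acid
Product: 26 (2R,3R)-2-[(2S,4S,6E)-4,6-dimethyloct-6-en-2-yl]-6-oxooxan-3-yl (2E,4E,6R)-8-[(tert-butyldimethylsilyl)oxy]-6-{[(tert-butyldimethylsilyl)oxy]methyl}-4-methylocta-2,4-dienoate, via mixed anhydride 25 (not isolated)
Conditions: 24, 2,4,6-trichlorobenzoyl chloride (1.2 equiv), Et3N (2.5 equiv), THF, 0 °C; then 15, DMAP (1.5 equiv), toluene, 0 → 23 °C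
Reagents that add atoms: none
Why: Yamaguchi esterification: the preformed mixed anhydride acylates the secondary alcohol with retention at ring C5 under DMAP catalysis at low temperature, so that acylation outruns translactonisation of the hydroxy lactone.

**Step 15**
Reactants: 26 (2R,3R)-2-[(2S,4S,6E)-4,6-dimethyloct-6-en-2-yl]-6-oxooxan-3-yl (2E,4E,6R)-8-[(tert-butyldimethylsilyl)oxy]-6-{[(tert-butyldimethylsilyl)oxy]methyl}-4-methylocta-2,4-dienoate
Product: 27 (2R,3R)-2-[(2S,4S,6E)-4,6-dimethyloct-6-en-2-yl]-6-oxooxan-3-yl (2E,4E,6R)-8-hydroxy-6-(hydroxymethyl)-4-methylocta-2,4-dienoate (CNP0257572.4)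
Conditions: HF·pyridine, pyridine, THF, 0 → 23 °C
Reagents that add atoms: none
Why: Fluoride cleaves the two primary silyl ethers under buffered, weakly acidic conditions that neither hydrolyse nor migrate either ester, giving the target.

## Compound list

1 | (S)-1-bromo-3-chloro-2-methylpropane | BrC[C@@H](C)CCl | starting material
2 | (E)-2-bromobut-2-ene | C/C=C(\C)Br | starting material
3 | (2R,4E)-1-chloro-2,4-dimethylhex-4-ene | C/C=C(\C)C[C@@H](C)CCl | intermediate
4 | ethyl (S)-lactate | C[C@H](O)C(=O)OCC | starting material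
5 | ethyl (2S)-2-[(trifluoromethanesulfonyl)oxy]propanoate | C[C@H](OS(=O)(=O)C(F)(F)F)C(=O)OCC | intermediate
6 | [(2R,4E)-2,4-dimethylhex-4-en-1-yl]magnesium chloride | C/C=C(\C)C[C@@H](C)C[Mg]Cl | intermediate
7 | ethyl (2S,4S,6E)-2,4,6-trimethyloct-6-enoate | C/C=C(\C)C[C@@H](C)C[C@H](C)C(=O)OCC | intermediate
8 | (2S,4S,6E)-2,4,6-trimethyloct-6-enal | C/C=C(\C)C[C@@H](C)C[C@H](C)C=O | intermediate
9 | 2-[(4-methoxyphenyl)methoxy]acetaldehyde | COc1ccc(COCC=O)cc1 | starting material
10 | (2R,3R,4S,6S,8E)-3-hydroxy-2-[(4-methoxyphenyl)methoxy]-4,6,8-trimethyldec-8-enal | C/C=C(\C)C[C@@H](C)C[C@H](C)[C@@H](O)[C@@H](OCc1ccc(OC)cc1)C=O | intermediate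
11 | (2R,3R,4S,6S,8E)-3-hydroxy-2-[(4-methoxyphenyl)methoxy]-4,6,8-trimethyldec-8-enoic acid | C/C=C(\C)C[C@@H](C)C[C@H](C)[C@@H](O)[C@@H](OCc1ccc(OC)cc1)C(=O)O | intermediate
12 | methyl acrylate | C=CC(=O)OC | starting material
13 | methyl (4R,5R,6S,8S,10E)-5-hydroxy-4-[(4-methoxyphenyl)methoxy]-6,8,10-trimethyldodec-10-enoate | C/C=C(\C)C[C@@H](C)C[C@H](C)[C@@H](O)[C@H](OCc1ccc(OC)cc1)CCC(=O)OC | intermediate
14 | (5R,6R)-6-[(2S,4S,6E)-4,6-dimethyloct-6-en-2-yl]-5-[(4-methoxyphenyl)methoxy]oxan-2-one | C/C=C(\C)C[C@@H](C)C[C@H](C)[C@H]1OC(=O)CC[C@H]1OCc1ccc(OC)cc1 | intermediate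
15 | (5R,6R)-6-[(2S,4S,6E)-4,6-dimethyloct-6-en-2-yl]-5-hydroxyoxan-2-one | C/C=C(\C)C[C@@H](C)C[C@H](C)[C@H]1OC(=O)CC[C@H]1O | intermediate
16 | furan-2(5H)-one | O=C1OCC=C1 | starting material
17 | (2-methylprop-1-en-1-yl)boronic acid | CC(C)=CB(O)O | starting material
18 | (4R)-4-(2-methylprop-1-en-1-yl)oxolan-2-one | O=C1C[C@H](C=C(C)C)CO1 | intermediate
19 | (2R)-2-(2-methylprop-1-en-1-yl)butane-1,4-diol | CC(C)=C[C@H](CO)CCO | intermediate
20 | (2R)-1,4-bis[(tert-butyldimethylsilyl)oxy]-2-(2-methylprop-1-en-1-yl)butane | CC(C)=C[C@H](CO[Si](C)(C)C(C)(C)C)CCO[Si](C)(C)C(C)(C)C | intermediate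
21 | (2E,4R)-6-[(tert-butyldimethylsilyl)oxy]-4-{[(tert-butyldimethylsilyl)oxy]methyl}-2-methylhex-2-en-1-ol | OC/C(C)=C/[C@H](CO[Si](C)(C)C(C)(C)C)CCO[Si](C)(C)C(C)(C)C | intermediate
22 | (2E,4R)-6-[(tert-butyldimethylsilyl)oxy]-4-{[(tert-butyldimethylsilyl)oxy]methyl}-2-methylhex-2-enal | O=C/C(C)=C/[C@H](CO[Si](C)(C)C(C)(C)C)CCO[Si](C)(C)C(C)(C)C | intermediate
23 | malonic acid | OC(=O)CC(=O)O | starting material
24 | (2E,4E,6R)-8-[(tert-butyldimethylsilyl)oxy]-6-{[(tert-butyldimethylsilyl)oxy]methyl}-4-methylocta-2,4-dienoic acid | OC(=O)/C=C/C(C)=C/[C@H](CO[Si](C)(C)C(C)(C)C)CCO[Si](C)(C)C(C)(C)C | intermediate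
25 | (2E,4E,6R)-8-[(tert-butyldimethylsilyl)oxy]-6-{[(tert-butyldimethylsilyl)oxy]methyl}-4-methylocta-2,4-dienoic 2,4,6-trichlorobenzoic anhydride | O=C(OC(=O)c1c(Cl)cc(Cl)cc1Cl)/C=C/C(C)=C/[C@H](CO[Si](C)(C)C(C)(C)C)CCO[Si](C)(C)C(C)(C)C | intermediate
26 | (2R,3R)-2-[(2S,4S,6E)-4,6-dimethyloct-6-en-2-yl]-6-oxooxan-3-yl (2E,4E,6R)-8-[(tert-butyldimethylsilyl)oxy]-6-{[(tert-butyldimethylsilyl)oxy]methyl}-4-methylocta-2,4-dienoate | C/C=C(\C)C[C@@H](C)C[C@H](C)[C@H]1OC(=O)CC[C@H]1OC(=O)/C=C/C(C)=C/[C@H](CO[Si](C)(C)C(C)(C)C)CCO[Si](C)(C)C(C)(C)C | intermediate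
27 | (2R,3R)-2-[(2S,4S,6E)-4,6-dimethyloct-6-en-2-yl]-6-oxooxan-3-yl (2E,4E,6R)-8-hydroxy-6-(hydroxymethyl)-4-methylocta-2,4-dienoate (CNP0257572.4) | C/C=C(\C)C[C@@H](C)C[C@H](C)[C@H]1OC(=O)CC[C@H]1OC(=O)/C=C/C(C)=C/[C@H](CO)CCO | target

## Step count and risks

Total step count: 15. Longest linear sequence: 9 steps (steps 1, 3, 4, 5, 6, 7, 8, 14, 15).

**Step 7 (radical addition and lactonisation).** The diastereoselectivity at ring C5 rests on a model and is not precedented for an acyclic β-hydroxy α-alkoxy radical; the radical can also be over-oxidised before it is trapped. The fallback is a reagent-controlled polar construction that sets out from aldehyde 8 and comes back to the route at 14. Aldehyde 8 is allylborated with the (Z)-γ-alkoxyallylborane made from allyl 4-methoxybenzyl ether (s-BuLi, THF, −78 °C; then (−)-Ipc2BOMe; then BF3·OEt2, −78 °C; NaOH/H2O2 work-up), which gives the threo homoallylic alcohol (3R,4R,5S,7S,9E)-3-[(4-methoxyphenyl)methoxy]-5,7,9-trimethylundeca-1,9-dien-4-ol F1. Linear-selective hydroformylation of its terminal alkene (Rh(acac)(CO)2, Xantphos, CO/H2 1:1, toluene, 60 °C) closes the lactol (5R,6R)-6-[(2S,4S,6E)-4,6-dimethyloct-6-en-2-yl]-5-[(4-methoxyphenyl)methoxy]oxan-2-ol F2, and oxidation with TEMPO (cat.) and PhI(OAc)2 in CH2Cl2 gives 14.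

**Step 5 (proline cross-aldol).** The donor 9 can self-condense and the α-branched aldehyde 8 can epimerise through its own enamine. The fallback is an auxiliary-controlled glycolate aldol that sets out from 8 and comes back at 14. Aldehyde 8 is added to the dibutylboron enolate (Bu2BOTf, Et3N, CH2Cl2, −78 → 0 °C) of (4S)-4-benzyl-3-{[(4-methoxyphenyl)methoxy]acetyl}-1,3-oxazolidin-2-one F3, itself prepared from [(4-methoxyphenyl)methoxy]acetic acid, pivaloyl chloride/Et3N and the lithiated oxazolidinone. This gives the syn adduct (4S)-4-benzyl-3-[(2S,3R,4S,6S,8E)-3-hydroxy-2-[(4-methoxyphenyl)methoxy]-4,6,8-trimethyldec-8-enoyl]-1,3-oxazolidin-2-one F4. LiOH/H2O2 (THF/H2O, 0 °C) releases (2S,3R,4S,6S,8E)-3-hydroxy-2-[(4-methoxyphenyl)methoxy]-4,6,8-trimethyldec-8-enoic acid F5, the C2 epimer of 11. Under the unchanged conditions of step 7, F5 gives the same radical and hence 13 and 14.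

**Step 14 (esterification).** The axial, hindered hydroxyl of 15 may acylate slowly, and the hydroxy lactone can translactonise to the γ-lactone under basic conditions. The fallback builds the dienoate by olefination instead; it sets out from 15 and comes back at 26. Alcohol 15 is acylated at −40 °C with the small, fast donor (diethoxyphosphoryl)acetyl chloride and pyridine in CH2Cl2 (no DMAP) to give (2R,3R)-2-[(2S,4S,6E)-4,6-dimethyloct-6-en-2-yl]-6-oxooxan-3-yl (diethoxyphosphoryl)acetate F6. Masamune–Roush olefination of F6 with enal 22 (LiCl, i-Pr2NEt, MeCN, 0 → 23 °C) forms the (2E) alkene and gives 26 directly.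

## Further compounds

F1 | step 7 | (3R,4R,5S,7S,9E)-3-[(4-methoxyphenyl)methoxy]-5,7,9-trimethylundeca-1,9-dien-4-ol | C/C=C(\C)C[C@@H](C)C[C@H](C)[C@@H](O)[C@H](OCc1ccc(OC)cc1)C=C
F2 | step 7 | (5R,6R)-6-[(2S,4S,6E)-4,6-dimethyloct-6-en-2-yl]-5-[(4-methoxyphenyl)methoxy]oxan-2-ol | C/C=C(\C)C[C@@H](C)C[C@H](C)[C@H]1OC(O)CC[C@H]1OCc1ccc(OC)cc1
F3 | step 5 | (4S)-4-benzyl-3-{[(4-methoxyphenyl)methoxy]acetyl}-1,3-oxazolidin-2-one | COc1ccc(COCC(=O)N2[C@@H](Cc3ccccc3)COC2=O)cc1
F4 | step 5 | (4S)-4-benzyl-3-[(2S,3R,4S,6S,8E)-3-hydroxy-2-[(4-methoxyphenyl)methoxy]-4,6,8-trimethyldec-8-enoyl]-1,3-oxazolidin-2-one | C/C=C(\C)C[C@@H](C)C[C@H](C)[C@@H](O)[C@H](OCc1ccc(OC)cc1)C(=O)N1[C@@H](Cc2ccccc2)COC1=O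
F5 | step 5 | (2S,3R,4S,6S,8E)-3-hydroxy-2-[(4-methoxyphenyl)methoxy]-4,6,8-trimethyldec-8-enoic acid | C/C=C(\C)C[C@@H](C)C[C@H](C)[C@@H](O)[C@H](OCc1ccc(OC)cc1)C(=O)O
F6 | step 14 | (2R,3R)-2-[(2S,4S,6E)-4,6-dimethyloct-6-en-2-yl]-6-oxooxan-3-yl (diethoxyphosphoryl)acetate | C/C=C(\C)C[C@@H](C)C[C@H](C)[C@H]1OC(=O)CC[C@H]1OC(=O)CP(=O)(OCC)OCC
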